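**Retrosynthetic overview**

- Feature: the naphthalene ring that carries the biaryl bond (ring C: C1', C2', C3', C4', C4a', C8a') has the aryl group on C1' and oxygen on C4', para to each other, with a second oxygen on the peri carbon C5'. This is the pattern left by a 2-oxyfuran (C2–O, C5–aryl) adding across a 3-oxybenzyne.
- Key disconnection: C4'–C4a' and C1'–C8a' are cut by an aryne Diels-Alder reaction between silyloxyfuran 13 and the benzyne from 21. The bridged ketal collapses to hydroxy-naphthalenone 24, which is carried on by Zn/AcOH aromatisation, O-methylation, hydrogenolysis and resolution.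
- Furan 13 comes from aldehyde 7, whose formyl carbon becomes C1'. The C7–C1' bond is therefore made by an ortho-formylation and not by an aryl-aryl coupling. The furan is built by propiolate addition, methylcuprate addition with lactonisation, and silylation.
- The isoquinoline comes from 2',6'-dihydroxyacetophenone by mono-triflation, Sonogashira coupling with propyne and ammonia annulation. Aryne precursor 21 comes from 3-(benzyloxy)phenol by carbamate-directed ortho-silylation.
- Ring order: pyridine ring of the isoquinoline, then the sacrificial butenolide/furan, then naphthalene ring C.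

Key step: step 12

Assumption: the target SMILES carries no descriptor for the C7–C1' axis. ent-Dioncophylleine A is taken to be the M atropisomer, so racemate 27 and resolved target 28 share one SMILES.

**Route**

Step 1
Reactants: 1 2',6'-dihydroxyacetophenone
Product: 2 2-acetyl-3-hydroxyphenyl trifluoromethanesulfonate
Conditions: Tf2O (1.0 equiv), pyridine, CH2Cl2, −78 → 0 °C
Reagents that add atoms: triflic anhydride, O=S(=O)(OS(=O)(=O)C(F)(F)F)C(F)(F)F
Why: O-sulfonylation of a phenol; the two hydroxyls are equivalent, and after the first triflation the remaining one is hydrogen-bonded to the acetyl oxygen on an electron-poorer ring, so one equivalent should stop at the mono-triflate.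

Step 2
Reactants: 2 2-acetyl-3-hydroxyphenyl trifluoromethanesulfonate; 3 propyne (excess)
Product: 4 1-[2-hydroxy-6-(prop-1-yn-1-yl)phenyl]ethan-1-one
Conditions: Pd(PPh3)2Cl2 (cat.), CuI (cat.), Et3N, DMF, 50 °C, sealed vessel
Reagents that add atoms: none
Why: Sonogashira coupling; the triflate ortho to the acetyl group is activated toward oxidative addition to zerovalent palladium, and the free phenol is tolerated under amine base.

Step 3
Reactants: 4 1-[2-hydroxy-6-(prop-1-yn-1-yl)phenyl]ethan-1-one
Product: 5 1,3-dimethylisoquinolin-8-ol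
Conditions: NH3 (7 M in MeOH), sealed tube, 100 °C
Reagents that add atoms: ammonia, N
Why: condensation to the N–H ketimine and 6-endo-dig addition of nitrogen to the alkyne (aza-annulation of an ortho-alkynylaryl ketone), driven by aromatisation to the isoquinoline.

Step 4
Reactants: 5 1,3-dimethylisoquinolin-8-ol
Product: 6 8-hydroxy-1,3-dimethylisoquinoline-7-carbaldehyde
Conditions: MgCl2, Et3N, (CH2O)n, MeCN, reflux; work-up at pH 7
Reagents that add atoms: paraformaldehyde (as formaldehyde), C=O
Why: magnesium-phenoxide-directed ortho-formylation (Casnati–Skattebøl reaction); formaldehyde is delivered inside the magnesium chelate to C7, the only free ortho position, and a second formaldehyde oxidises the hydroxymethyl intermediate by hydride transfer, so C5 is left alone.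

Step 5
Reactants: 6 8-hydroxy-1,3-dimethylisoquinoline-7-carbaldehyde
Product: 7 8-(benzyloxy)-1,3-dimethylisoquinoline-7-carbaldehyde
Conditions: BnBr, K2CO3, DMF, 60 °C
Reagents that add atoms: benzyl bromide, BrCc1ccccc1
Why: Williamson ether synthesis; the phenoxide is far more nucleophilic than the ring nitrogen, which is flanked by two methyl groups.

Step 6
Reactants: 7 8-(benzyloxy)-1,3-dimethylisoquinoline-7-carbaldehyde; 8 ethyl propiolate
Product: 10 ethyl (±)-4-[8-(benzyloxy)-1,3-dimethylisoquinolin-7-yl]-4-hydroxybut-2-ynoate, via lithium (ethoxycarbonyl)acetylide 9 (not isolated)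
Conditions: 8, LDA, THF, −78 °C; then 7, −78 °C; aq. NH4Cl
Reagents that add atoms: lithium diisopropylamide, [Li+].CC(C)[N-]C(C)C (lithium in 9 only)
Why: 1,2-addition of a lithium acetylide to an aldehyde at −78 °C, where the acetylide is stable; the carbinol centre forms as a racemate, which does not matter because step 8 erases it.

Step 7
Reactants: 10 ethyl (±)-4-[8-(benzyloxy)-1,3-dimethylisoquinolin-7-yl]-4-hydroxybut-2-ynoate
Product: 12 (±)-5-[8-(benzyloxy)-1,3-dimethylisoquinolin-7-yl]-4-methylfuran-2(5H)-one, via Z-hydroxy enoate 11 (not isolated)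
Conditions: Me2CuLi (3 equiv), THF, −78 °C; MeOH then aq. NH4Cl, −78 °C → rt
Reagents that add atoms: lithium dimethylcuprate, [Li+].C[Cu-]C
Why: syn-carbocupration (conjugate addition of a cuprate to an ynoate) puts methyl on C3 and, after protonation with retention, the carbinol carbon cis to the ester, so Z-hydroxy enoate 11 should close to the butenolide by lactonisation; the racemic carbinol centre is untouched.

Step 8
Reactants: 12 (±)-5-[8-(benzyloxy)-1,3-dimethylisoquinolin-7-yl]-4-methylfuran-2(5H)-one
Product: 13 8-(benzyloxy)-1,3-dimethyl-7-[3-methyl-5-(triisopropylsilyloxy)furan-2-yl]isoquinoline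
Conditions: TIPSOTf, Et3N, CH2Cl2, 0 °C → rt
Reagents that add atoms: triisopropylsilyl triflate, CC(C)[Si](OS(=O)(=O)C(F)(F)F)(C(C)C)C(C)C
Why: soft enolisation with a silyl triflate and an amine; O-silylation of the lactone carbonyl and loss of the benzylic γ-proton at C5 give the aromatic 2-silyloxyfuran and erase the C5 stereocentre.

Step 9
Reactants: 14 3-(benzyloxy)phenol
Product: 15 3-(benzyloxy)phenyl isopropylcarbamate
Conditions: i-PrNCO, Et3N (cat.), CH2Cl2, rt
Reagents that add atoms: isopropyl isocyanate, CC(C)N=C=O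
Why: carbamoylation of a phenol with an isocyanate, which installs the directing group for metalation.

Step 10
Reactants: 15 3-(benzyloxy)phenyl isopropylcarbamate
Product: 19 3-(benzyloxy)-2-(trimethylsilyl)phenyl isopropylcarbamate, via N-silyl carbamate 16 (not isolated), via 2-lithio N-silyl carbamate 17 (not isolated), via N-silyl C-silyl carbamate 18 (not isolated)
Conditions: TBSOTf, TMEDA, Et2O, 0 °C → rt; n-BuLi, TMEDA, −78 °C; Me3SiCl, −78 °C → rt; aq. NaHSO4
Reagents that add atoms: tert-butyldimethylsilyl triflate, CC(C)(C)[Si](C)(C)OS(=O)(=O)C(F)(F)F (silicon on nitrogen in 16 to 18 only); n-butyllithium, [Li]CCCC (lithium in 17 only); chlorotrimethylsilane, C[Si](C)(C)Cl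
Why: directed ortho-metalation after in situ N-silylation; the carbamate and the benzyloxy oxygen together direct lithium to C2 between them, a site that should be lithiated faster at −78 °C than the benzylic CH2, and the aryllithium is trapped by Me3SiCl before acidic work-up removes the N-silyl group.

Step 11
Reactants: 19 3-(benzyloxy)-2-(trimethylsilyl)phenyl isopropylcarbamate
Product: 21 3-(benzyloxy)-2-(trimethylsilyl)phenyl trifluoromethanesulfonate, via 3-(benzyloxy)-2-(trimethylsilyl)phenol 20 (not isolated)
Conditions: DBU, Et2NH, MeCN, 40 °C; then PhNTf2, rt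
Reagents that add atoms: N-phenylbis(trifluoromethanesulfonimide), O=S(=O)(N(c1ccccc1)S(=O)(=O)C(F)(F)F)C(F)(F)F
Why: base-induced E1cB cleavage of the N–H carbamate (the isocyanate is trapped by Et2NH as a urea) followed by sulfonylation of the phenoxide in the same flask, the usual one-pot conversion of ortho-silylaryl carbamates into ortho-silylaryl triflates.

Step 12
Reactants: 13 8-(benzyloxy)-1,3-dimethyl-7-[3-methyl-5-(triisopropylsilyloxy)furan-2-yl]isoquinoline; 21 3-(benzyloxy)-2-(trimethylsilyl)phenyl trifluoromethanesulfonate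
Product: 24 (±)-4-[8-(benzyloxy)-1,3-dimethylisoquinolin-7-yl]-8-(benzyloxy)-4-hydroxy-3-methylnaphthalen-1(4H)-one, via 3-(benzyloxy)benzyne 22 (not isolated), via oxa-bridged cycloadduct 23 (not isolated)
Conditions: 21 (1.5 equiv, slow addition), CsF (4 equiv), MeCN/toluene 1:1, rt; aq. NH4Cl
Reagents that add atoms: none
Why: Fluoride attacks the trimethylsilyl group of 21 and triflate leaves in a 1,2-elimination to give aryne 22, which adds across C2 and C5 of the electron-rich furan 13 in a concerted but asynchronous [4+2] cycloaddition; in the bridged ketal 23 the silyloxy oxygen then pushes the oxygen bridge open at C4', and loss of the silyl group to fluoride leaves the C4' ketone and the C1' alkoxide, which is protonated on work-up. The closest known reaction type is the aryne Diels-Alder reaction of 2-alkoxy- and 2-silyloxyfurans with opening of the bridged ketal, and aryne additions to 2,5-disubstituted furans are routine. Ring C is closed by this intermolecular [4+2] cycloaddition, which forms C4'–C4a' and C1'–C8a' in one operation, the furan oxygen ending as the C1' hydroxyl. The C1' stereocentre forms as a racemate with no controlling element, which is acceptable because step 13 removes it. The step needs one orientation of the two partners, and both agree on it: the furan is most nucleophilic at its aryl-bearing C5, and the aryne, polarised by the inductive pull of the benzyloxy group, is most electrophilic and least crowded at the carbon remote from that group, so C1' bonds there and the C4' oxygen ends peri to the C5' oxygen. It also needs chemoselectivity, which should come from the bulk of the triisopropylsilyl group (fluoride attack is slow compared with attack on the aryl–SiMe3 bond next to a triflate) and from the two methyl groups flanking the isoquinoline nitrogen, which keep it from capturing the aryne.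

Step 13
Reactants: 24 (±)-4-[8-(benzyloxy)-1,3-dimethylisoquinolin-7-yl]-8-(benzyloxy)-4-hydroxy-3-methylnaphthalen-1(4H)-one
Product: 25 (±)-4-[8-(benzyloxy)-1,3-dimethylisoquinolin-7-yl]-8-(benzyloxy)-3-methylnaphthalen-1-ol
Conditions: Zn dust, AcOH, rt → 60 °C
Reagents that add atoms: none
Why: dissolving-metal reduction of a para-quinol (vinylogous α-hydroxy ketone); electron transfer from zinc to the enone expels the C1' hydroxyl as water and the dienol tautomerises to the naphthol, which removes the C1' stereocentre and creates the C7–C1' biaryl axis as a racemate.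

Step 14
Reactants: 25 (±)-4-[8-(benzyloxy)-1,3-dimethylisoquinolin-7-yl]-8-(benzyloxy)-3-methylnaphthalen-1-ol
Product: 26 (±)-8-(benzyloxy)-7-[5-(benzyloxy)-4-methoxy-2-methylnaphthalen-1-yl]-1,3-dimethylisoquinoline
Conditions: MeI (1.2 equiv), K2CO3, acetone, rt → 40 °C
Reagents that add atoms: iodomethane, CI
Why: Williamson O-methylation; the naphtholate should react much faster with MeI than the methyl-flanked isoquinoline nitrogen, so a slight excess of MeI suffices.

Step 15
Reactants: 26 (±)-8-(benzyloxy)-7-[5-(benzyloxy)-4-methoxy-2-methylnaphthalen-1-yl]-1,3-dimethylisoquinoline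
Product: 27 (±)-7-(5-hydroxy-4-methoxy-2-methylnaphthalen-1-yl)-1,3-dimethylisoquinolin-8-ol
Conditions: H2 (1 atm), Pd/C, EtOAc/MeOH, rt
Reagents that add atoms: none
Why: heterogeneous hydrogenolysis of both aryl benzyl ethers over palladium on carbon at 1 atm, conditions under which the methyl ether and the naphthalene and isoquinoline rings should not be reduced.

Step 16
Reactants: 27 (±)-7-(5-hydroxy-4-methoxy-2-methylnaphthalen-1-yl)-1,3-dimethylisoquinolin-8-ol
Product: 28 ent-dioncophylleine A (M atropisomer)
Conditions: preparative HPLC on a cellulose tris(3,5-dimethylphenylcarbamate) phase, hexane/i-PrOH/Et2NH, rt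
Reagents that add atoms: none
Why: resolution by chromatography on a chiral stationary phase; rotation about the C7–C1' axis is blocked by three ortho substituents (C8–OH, C2'–CH3 and the fused ring at C8a'), so the atropisomers should be configurationally stable at room temperature and the M enantiomer can be collected and assigned by its CD spectrum.

**Compound list**

1 | 2',6'-dihydroxyacetophenone | CC(=O)c1c(O)cccc1O | starting material
2 | 2-acetyl-3-hydroxyphenyl trifluoromethanesulfonate | CC(=O)c1c(O)cccc1OS(=O)(=O)C(F)(F)F | intermediate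
3 | propyne | CC#C | starting material
4 | 1-[2-hydroxy-6-(prop-1-yn-1-yl)phenyl]ethan-1-one | CC#Cc1cccc(O)c1C(C)=O | intermediate
5 | 1,3-dimethylisoquinolin-8-ol | Cc1cc2cccc(O)c2c(C)n1 | intermediate
6 | 8-hydroxy-1,3-dimethylisoquinoline-7-carbaldehyde | Cc1cc2ccc(C=O)c(O)c2c(C)n1 | intermediate
7 | 8-(benzyloxy)-1,3-dimethylisoquinoline-7-carbaldehyde | Cc1cc2ccc(C=O)c(OCc3ccccc3)c2c(C)n1 | intermediate
8 | ethyl propiolate | C#CC(=O)OCC | starting material
9 | lithium (ethoxycarbonyl)acetylide | [Li]C#CC(=O)OCC | intermediate (not isolated)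
10 | ethyl 4-[8-(benzyloxy)-1,3-dimethylisoquinolin-7-yl]-4-hydroxybut-2-ynoate (racemic, one enantiomer drawn) | CCOC(=O)C#C[C@H](O)c1ccc2cc(C)nc(C)c2c1OCc1ccccc1 | intermediate
11 | ethyl (Z)-4-[8-(benzyloxy)-1,3-dimethylisoquinolin-7-yl]-4-hydroxy-3-methylbut-2-enoate (racemic, one enantiomer drawn) | CCOC(=O)/C=C(C)\[C@H](O)c1ccc2cc(C)nc(C)c2c1OCc1ccccc1 | intermediate (not isolated)
12 | 5-[8-(benzyloxy)-1,3-dimethylisoquinolin-7-yl]-4-methylfuran-2(5H)-one (racemic, one enantiomer drawn) | O=C1C=C(C)[C@@H](c2ccc3cc(C)nc(C)c3c2OCc2ccccc2)O1 | intermediate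
13 | 8-(benzyloxy)-1,3-dimethyl-7-[3-methyl-5-(triisopropylsilyloxy)furan-2-yl]isoquinoline | CC(C)[Si](Oc1cc(C)c(o1)-c1ccc2cc(C)nc(C)c2c1OCc1ccccc1)(C(C)C)C(C)C | intermediate
14 | 3-(benzyloxy)phenol | Oc1cccc(OCc2ccccc2)c1 | starting material
15 | 3-(benzyloxy)phenyl isopropylcarbamate | CC(C)NC(=O)Oc1cccc(OCc2ccccc2)c1 | intermediate
16 | 3-(benzyloxy)phenyl N-(tert-butyldimethylsilyl)-N-isopropylcarbamate | CC(C)N(C(=O)Oc1cccc(OCc2ccccc2)c1)[Si](C)(C)C(C)(C)C | intermediate (not isolated)
17 | 2-lithio derivative of 16 | CC(C)N(C(=O)Oc1cccc(OCc2ccccc2)c1[Li])[Si](C)(C)C(C)(C)C | intermediate (not isolated)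
18 | 3-(benzyloxy)-2-(trimethylsilyl)phenyl N-(tert-butyldimethylsilyl)-N-isopropylcarbamate | CC(C)N(C(=O)Oc1cccc(OCc2ccccc2)c1[Si](C)(C)C)[Si](C)(C)C(C)(C)C | intermediate (not isolated)
19 | 3-(benzyloxy)-2-(trimethylsilyl)phenyl isopropylcarbamate | CC(C)NC(=O)Oc1cccc(OCc2ccccc2)c1[Si](C)(C)C | intermediate
20 | 3-(benzyloxy)-2-(trimethylsilyl)phenol | C[Si](C)(C)c1c(O)cccc1OCc1ccccc1 | intermediate (not isolated)
21 | 3-(benzyloxy)-2-(trimethylsilyl)phenyl trifluoromethanesulfonate | C[Si](C)(C)c1c(OCc2ccccc2)cccc1OS(=O)(=O)C(F)(F)F | intermediate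
22 | 3-(benzyloxy)benzyne | C1#CC(OCc2ccccc2)=CC=C1 | intermediate (not isolated)
23 | 7-[5-(benzyloxy)-2-methyl-4-(triisopropylsilyloxy)-1,4-dihydro-1,4-epoxynaphthalen-1-yl]-8-(benzyloxy)-1,3-dimethylisoquinoline (racemic, one enantiomer drawn; relative configuration fixed by the bridge) | CC1=C[C@]2(O[Si](C(C)C)(C(C)C)C(C)C)O[C@@]1(c1ccc3cc(C)nc(C)c3c1OCc1ccccc1)c1cccc(OCc3ccccc3)c12 | intermediate (not isolated)
24 | 4-[8-(benzyloxy)-1,3-dimethylisoquinolin-7-yl]-8-(benzyloxy)-4-hydroxy-3-methylnaphthalen-1(4H)-one (racemic, one enantiomer drawn) | O=C1C=C(C)[C@](O)(c2ccc3cc(C)nc(C)c3c2OCc2ccccc2)c2cccc(OCc3ccccc3)c12 | intermediate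
25 | 4-[8-(benzyloxy)-1,3-dimethylisoquinolin-7-yl]-8-(benzyloxy)-3-methylnaphthalen-1-ol (racemic about the axis) | Oc1cc(C)c(-c2ccc3cc(C)nc(C)c3c2OCc2ccccc2)c2cccc(OCc3ccccc3)c12 | intermediate
26 | 8-(benzyloxy)-7-[5-(benzyloxy)-4-methoxy-2-methylnaphthalen-1-yl]-1,3-dimethylisoquinoline (racemic about the axis) | COc1cc(C)c(-c2ccc3cc(C)nc(C)c3c2OCc2ccccc2)c2cccc(OCc3ccccc3)c12 | intermediate
27 | 7-(5-hydroxy-4-methoxy-2-methylnaphthalen-1-yl)-1,3-dimethylisoquinolin-8-ol (racemic about the axis) | COc1cc(C)c(-c2ccc3cc(C)nc(C)c3c2O)c2cccc(O)c12 | intermediate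
28 | ent-dioncophylleine A (M atropisomer) | COc1cc(C)c(-c2ccc3cc(C)nc(C)c3c2O)c2cccc(O)c12 | target

**Step count**

Total: 16 steps. Longest linear sequence: 13 steps (steps 1 to 8, then 12 to 16). The aryne branch (steps 9 to 11) joins at step 12.

**Steps most likely to fail**

1. Step 12 (key step). Cycloaddition at the aryl-shielded, fully substituted furan terminus may be slow. Fluoride cleavage of the silyl ketene acetal, and capture of the aryne by the isoquinoline nitrogen or by itself, could then consume the partners. The fallback sets out from 5 and 21 and returns at 25. It builds ring C on an unhindered furan and makes the C7–C1' bond afterwards by Suzuki–Miyaura coupling. Ortho-bromination of 5 (NBS, i-Pr2NH cat., CH2Cl2) should give 7-bromo-1,3-dimethylisoquinolin-8-ol F1. Benzylation (BnBr, K2CO3, DMF) should give 8-(benzyloxy)-7-bromo-1,3-dimethylisoquinoline F2, and Miyaura borylation (B2pin2, Pd(dppf)Cl2, KOAc, dioxane) the pinacol boronate 8-(benzyloxy)-1,3-dimethyl-7-(4,4,5,5-tetramethyl-1,3,2-dioxaborolan-2-yl)isoquinoline F3. Commercial 4-methylfuran-2(5H)-one is silylated (TIPSOTf, Et3N) to 4-methyl-2-(triisopropylsilyloxy)furan F4. With benzyne 22 generated from 21 (CsF, MeCN), the same cycloaddition and ketal opening, now ending with loss of the C1' proton, should give 5-(benzyloxy)-2-methyl-4-(triisopropylsilyloxy)naphthalen-1-ol F5. Tf2O/pyridine converts this to 5-(benzyloxy)-2-methyl-4-(triisopropylsilyloxy)naphthalen-1-yl triflate F6. Coupling of F3 with F6 (Pd(OAc)2, SPhos, K3PO4, toluene/H2O, 100 °C) should give the triisopropylsilyl ether of 25 F7, and TBAF in THF returns 25.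

2. Step 4. Formylation of the weakly nucleophilic hydroxyisoquinoline may stall, and formaldehyde may condense at the acidic C1 methyl group. The fallback sets out from 5 and returns at 7. It replaces electrophilic formylation by cross-coupling and oxidative cleavage. 8-(Benzyloxy)-7-bromo-1,3-dimethylisoquinoline F2, made from 5 through 7-bromo-1,3-dimethylisoquinolin-8-ol F1 as described above, is vinylated with potassium vinyltrifluoroborate (Pd(dppf)Cl2, Cs2CO3, THF/H2O) to 8-(benzyloxy)-7-ethenyl-1,3-dimethylisoquinoline F8. Lemieux–Johnson cleavage (OsO4 cat., NaIO4, 2,6-lutidine, dioxane/H2O) then gives 7.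

3. Step 7. The alkenylcopper intermediate may equilibrate through its allenolate before protonation. That would scramble the alkene geometry and leave E-enoate that cannot lactonise. The fallback sets out from 7 and returns at 12. It closes the butenolide by ring-closing metathesis. Addition of isopropenylmagnesium bromide to 7 (THF, 0 °C) should give 1-[8-(benzyloxy)-1,3-dimethylisoquinolin-7-yl]-2-methylprop-2-en-1-ol F9. Acylation with acryloyl chloride (Et3N, DMAP, CH2Cl2) gives 1-[8-(benzyloxy)-1,3-dimethylisoquinolin-7-yl]-2-methylprop-2-en-1-yl acrylate F10. The second-generation Grubbs catalyst (toluene, 80 °C) then closes 12 with loss of ethene.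

**Further compounds**

F1 | step 12 | 7-bromo-1,3-dimethylisoquinolin-8-ol | Cc1cc2ccc(Br)c(O)c2c(C)n1
F2 | step 12 | 8-(benzyloxy)-7-bromo-1,3-dimethylisoquinoline | Cc1cc2ccc(Br)c(OCc3ccccc3)c2c(C)n1
F3 | step 12 | 8-(benzyloxy)-1,3-dimethyl-7-(4,4,5,5-tetramethyl-1,3,2-dioxaborolan-2-yl)isoquinoline | Cc1cc2ccc(B3OC(C)(C)C(C)(C)O3)c(OCc3ccccc3)c2c(C)n1
F4 | step 12 | 4-methyl-2-(triisopropylsilyloxy)furan | Cc1coc(O[Si](C(C)C)(C(C)C)C(C)C)c1
F5 | step 12 | 5-(benzyloxy)-2-methyl-4-(triisopropylsilyloxy)naphthalen-1-ol | Oc1c(C)cc(O[Si](C(C)C)(C(C)C)C(C)C)c2c(OCc3ccccc3)cccc12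
F6 | step 12 | 5-(benzyloxy)-2-methyl-4-(triisopropylsilyloxy)naphthalen-1-yl trifluoromethanesulfonate | Cc1cc(O[Si](C(C)C)(C(C)C)C(C)C)c2c(OCc3ccccc3)cccc2c1OS(=O)(=O)C(F)(F)F
F7 | step 12 | 8-(benzyloxy)-7-[5-(benzyloxy)-2-methyl-4-(triisopropylsilyloxy)naphthalen-1-yl]-1,3-dimethylisoquinoline (racemic about the axis) | Cc1cc(O[Si](C(C)C)(C(C)C)C(C)C)c2c(OCc3ccccc3)cccc2c1-c1ccc2cc(C)nc(C)c2c1OCc1ccccc1
F8 | step 4 | 8-(benzyloxy)-7-ethenyl-1,3-dimethylisoquinoline | Cc1cc2ccc(C=C)c(OCc3ccccc3)c2c(C)n1
F9 | step 7 | 1-[8-(benzyloxy)-1,3-dimethylisoquinolin-7-yl]-2-methylprop-2-en-1-ol (racemic) | C=C(C)C(O)c1ccc2cc(C)nc(C)c2c1OCc1ccccc1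
F10 | step 7 | 1-[8-(benzyloxy)-1,3-dimethylisoquinolin-7-yl]-2-methylprop-2-en-1-yl acrylate (racemic) | C=CC(=O)OC(C(C)=C)c1ccc2cc(C)nc(C)c2c1OCc1ccccc1
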